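If other capture product and target grow side by side from one substrate, compare their rates at one moment, then ask how that comparison drifts.

| flask | substrate | first nucleophile | second nucleophile | remark | time |
|---|---|---|---|---|---|
| west | 39 mM | 58.5 mM | 98 mM | run made earlier |  |
| south-west | 39 mM | 58.5 mM | 150 mM | run made earlier |  |
| flask | 39 mM | 58.5 mM | 195 mM |  | 50 min |

| run | time / min | other capture product / % | target / % | substrate / % |
|---|---|---|---|---|
| west | 4.00 | 18.6 | 37.1 | 32.7 |
| west | 6.00 | 25.7 | 40.2 | 17.0 |
| west | 12.0 | 34.3 | 46.2 | 0.6 |
| west | 20.0 | 37.5 | 45.3 | 0 |
| west | 30.0 | 38.5 | 47.2 | 0 |
| west | 50.0 | 37.1 | 44.4 | 0.3 |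
| south-west | 4.00 | 25.5 | 34.2 | 30.5 |
| south-west | 6.00 | 32.2 | 38.1 | 15.0 |
| south-west | 12.0 | 43.8 | 40.3 | 2.0 |
| south-west | 20.0 | 44.9 | 41.7 | 0.5 |
| south-west | 30.0 | 43.9 | 39.7 | 0.2 |
| south-west | 50.0 | 46.5 | 39.0 | 0.5 |

(readings scatter by 1 percentage point)

- the analysis behind the earlier runs scatters by 1 percentage point, standard deviation
- a reading or a percentage of target counts all its forms, free or not

* share of other capture product in other capture product plus target at 30 s
* share of other capture product in other capture product plus target at 50 min
* which of other capture product and target there is more of at 50 min

Two chemists dispute the flask with c(second nucleophile) at 195 mM. They share one estimate of its start. Read back from the west readings, the ratio of other capture product to target at zero time is about 0.3. The flask has twice that c(second nucleophile), so they estimate about 0.6 for it.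

The first chemist holds that this split lasts. Target then leads at 50 min, with a share near 38 %.

The second chemist looks at the drift. West goes from 0.501 at 4.00 min to 0.836 at 50.0 min, so the start is not the end. West ends with less other capture product than target. South-west ends with more.

My own reckoning takes this side. Pooling both runs gives 8.18 /M, the end split: final other capture product over final target, per unit of c(second nucleophile). It is a lump read from scattered readings: west alone gives 8.53 /M, south-west alone 7.95 /M. For the flask it gives a ratio of 1.60, above one, and a share of 61.5 %.

The forecast takes the same side with a lower number: “The final ratio is sublinear in second nucleophile”. It says 38 % early, 57 % late, and other capture product ahead.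

The flask gives 33.2 % at 30 s and 57.7 % at 50 min. The share at 30 s is a ratio of 0.497, against the estimate of 0.6 for the start. It ends with 50.1 % of other capture product against 36.7 % of target, so other capture product leads. The forecast held. The end ratio is 1.37, which makes the end split here 7.00 /M, below the pooled value.

    first nucleophile + target ⇌ idle adduct, settled at all times (K = 58.0 /M)
    second nucleophile + intermediate → other capture product (k = 8.62 /M/min)
    2 first nucleophile → homo dimer (k = 3.18 /M/min)
    substrate → intermediate (k = 0.276 /min)
    substrate + target → side product (k = 4.59 /M/min)
    first nucleophile + intermediate → target (k = 66.7 /M/min)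

The first chemist keeps a region. In the flask, target stays ahead until 4.58 min. The neighbour charged with 49 mM of second nucleophile has a share of 11.2 % at 30 s. There the end split gives a ratio of 0.401, below one, and a share of 28.6 %, so target should lead. The neighbour does end with target ahead. Its share is 31.8 %, with 55.2 % of target against 25.7 % of other capture product.

The earlier runs and the new flask stem from a simulated flask for substances that don't exist.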